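Two final targets and one verdict between them are asked.

- the flask that ends with the higher amount of target, in percent of the substrate charged, or "neither" when 2 percentage points or less lies between them (midnight / dusk / neither)
- final target, as a percentage of the substrate charged, in midnight
- final target, as a percentage of the substrate charged, in dusk

| flask | substrate | remark | time |
|---|---|---|---|
| delta | 0.011 M | run made earlier |  |
| gamma | 0.048 M | run made earlier |  |
| midnight | 0.057 M |  | 30 min |
| dusk | 0.020 M |  | 10 min |

| run | time / min | target / % |
|---|---|---|
| delta | 2.50 | 3.4 |
| delta | 4.00 | 6.5 |
| delta | 6.00 | 12.6 |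
| delta | 10.0 | 25.1 |
| delta | 20.0 | 50.1 |
| delta | 30.0 | 61.8 |
| gamma | 2.00 | 2.0 |
| gamma | 6.00 | 11.0 |
| gamma | 10.0 | 19.1 |
| gamma | 15.0 | 29.3 |
| gamma | 25.0 | 41.1 |
| gamma | 30.0 | 44.0 |

(each reading ± 0.5 percentage points)

- in percentages every species weighs as the substrate in it: one self-condensation product counts as two
- what may be going on: substrate -> intermediate A; intermediate A -> intermediate B; intermediate B -> intermediate C; intermediate A -> target; intermediate C -> side product; 2 substrate -> self-condensation product

Two substrate meet in the self-condensation step, so that loss should weigh more as the charge rises. At a fixed time, then, take the target as a loss-free fraction of the charge divided by one plus a load, with the load in step with the charge; the kept fraction, one over that sum, is in effect a selectivity. Begin at 30.0 min by treating delta as loss-free, which gives gamma a load of 0.405. But delta carries 0.229 of gamma's load, so put that back in. The second round gives 0.535, and the rounds tend to 0.597, gamma's load, the excess of its loss-free target over its target, as a fraction of that target.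

Scaling by charge from delta's readings at each flask's time, and assuming that the load read at 30.0 min also holds at dusk's 10 min, I expect 41.1% in midnight and 22.9% in dusk, so I expect midnight to end higher. The forecast gives 41% (39% to 43%) and 23.4% (22% to 24.8%), a dusk above mine, and says “Midnight ends far higher”. The simulation gives 41.2% in midnight and 23.1% in dusk, so midnight ends higher.

    substrate → intermediate A (k = 0.00188 s⁻¹)
    intermediate A → intermediate B (k = 3.22 × 10⁻⁴ s⁻¹)
    intermediate B → intermediate C (k = 0.00190 s⁻¹)
    intermediate A → target (k = 0.00168 s⁻¹)
    intermediate C → side product (k = 2.40 × 10⁻⁴ s⁻¹)
    2 substrate → self-condensation product (k = 0.0334 M⁻¹ s⁻¹)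

Midnight's self-condensation product reads 44.9% at 15.0 min and 45.3% at 30.0 min. Now read midnight earlier, at 20 min, and apply the loads read at 30.0 min to delta's 50.1% at 20.0 min: that gives 33.3%. The neighbouring flask holds 34.1% of target.

(All runs were generated by integration with constants of no real substance, noise included.)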